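**Retrosynthetic overview**
1. Target ⇐ its aryl bromide analogue: the phenol C–O bond is made last (Ar–Br → Ar–OH), so the phenol never needs a protecting group.
2. Aryl bromide lactone ⇐ (R)-β-(3,4-dimethoxybenzyl)-γ-butyrolactone + 3-bromo-4,5-dimethoxybenzyl bromide (trans-selective enolate alkylation sets C3).
3. (R)-Lactone ⇐ prochiral 3-(3,4-dimethoxybenzyl)cyclobutanone by catalytic enantioselective Baeyer–Villiger oxygen insertion: the key C–O bond, which closes the lactone and sets C4.
4. Cyclobutanone ⇐ methyl eugenol + dichloroketene ([2+2], then dechlorination).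
5. Ring order: temporary cyclobutanone first, then the γ-lactone by ring expansion; both arenes are bought.

**Assumptions:** The target is the trans-(3R,4R) lactone, taken as ≥98% ee. 3-Bromo-4,5-dimethoxybenzyl alcohol (9) is bought as a catalogue compound. Which antipode of the step 3 catalyst gives (R)-8 is fixed by one test run; both antipodes are equally accessible.

**Route**

Step 1
Reactants: 1 methyl eugenol (4-allyl-1,2-dimethoxybenzene); 2 trichloroacetyl chloride
Product: 4 rac-2,2-dichloro-3-(3,4-dimethoxybenzyl)cyclobutan-1-one, via dichloroketene 3 (not isolated)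
Conditions: Zn–Cu couple, Et2O/DME, reflux, slow addition of 2
Reagents that add atoms: none
Why: Thermal ketene–alkene [2+2] cycloaddition; dichloroketene (from 2 by zinc dehalogenation) bonds its carbonyl carbon to the terminal CH2 of the alkene, giving only the 2,2-dichloro-3-substituted cyclobutanone, and the racemic stereocentre formed is erased in step 2.

Step 2
Reactants: 4 rac-2,2-dichloro-3-(3,4-dimethoxybenzyl)cyclobutan-1-one
Product: 6 3-(3,4-dimethoxybenzyl)cyclobutan-1-one, via monochloro ketone 5 (not isolated)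
Conditions: Zn dust, AcOH, rt → 60 °C
Reagents that add atoms: none
Why: Zinc reductive dehalogenation of an α,α-dichloro ketone (via zinc enolates) leaves ring and aryl ethers untouched and makes C3 a prochiral centre flanked by two enantiotopic CH2–C(O) bonds.

Step 3
Reactants: 6 3-(3,4-dimethoxybenzyl)cyclobutan-1-one
Product: 8 (R)-4-(3,4-dimethoxybenzyl)dihydrofuran-2(3H)-one, via Criegee adduct 7 (not isolated)
Conditions: confined C2-symmetric imidodiphosphoric acid built from two 3,3'-bis(2,4,6-triethylphenyl)-BINOL units (5 mol%), 35% aq H2O2 (1.5 equiv), CHCl3, −40 °C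
Reagents that add atoms: hydrogen peroxide, OO
Why: Proposed new method: a confined imidodiphosphoric acid, not yet used for Baeyer–Villiger chemistry, binds ketone 6 and H2O2 on its P–OH/P=O pair so that Criegee adduct 7 forms and rearranges inside a narrow chiral pocket where only one of the two enantiotopic CH2–C(O) bonds can lie antiperiplanar to the O–O bond while the veratrylmethyl group points out of the cavity; that CH2 migrates to oxygen with loss of water, which makes the lactone C–O bond and sets C4 as (R) by desymmetrisation; the closest known reactions are the BINOL-phosphoric-acid-catalysed Baeyer–Villiger desymmetrisation of 3-substituted cyclobutanones with aqueous H2O2 and the sulfoxidation with aqueous H2O2 catalysed by the same confined acid class.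

Step 4
Reactants: 9 3-bromo-4,5-dimethoxybenzyl alcohol
Product: 10 3-bromo-4,5-dimethoxybenzyl bromide
Conditions: PBr3 (0.4 equiv), CH2Cl2, 0 °C → rt
Reagents that add atoms: phosphorus tribromide, BrP(Br)Br
Why: PBr3 bromination of a primary benzylic alcohol (SN2 on the phosphite ester); nothing else in 9 reacts.

Step 5
Reactants: 8 (R)-4-(3,4-dimethoxybenzyl)dihydrofuran-2(3H)-one; 10 3-bromo-4,5-dimethoxybenzyl bromide
Product: 12 (3R,4R)-3-(3-bromo-4,5-dimethoxybenzyl)-4-(3,4-dimethoxybenzyl)dihydrofuran-2(3H)-one, via lithium enolate 11 (not isolated)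
Conditions: LiHMDS (1.05 equiv), THF, −78 °C; then 10 (1.15 equiv), DMPU, −78 → −40 °C; aq NH4Cl
Reagents that add atoms: none
Why: Lactone enolate alkylation (SN2); the benzyl bromide attacks the planar lithium enolate on the face opposite the C4 veratrylmethyl group, so C3 is set trans (3R), the usual outcome for β-benzyl-γ-butyrolactones, and the amide base does not touch the aryl bromide.

Step 6
Reactants: 12 (3R,4R)-3-(3-bromo-4,5-dimethoxybenzyl)-4-(3,4-dimethoxybenzyl)dihydrofuran-2(3H)-one
Product: 14 (3R,4R)-4-(3,4-dimethoxybenzyl)-3-(3-hydroxy-4,5-dimethoxybenzyl)dihydrofuran-2(3H)-one, via aryl boronate 13 (not isolated)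
Conditions: B2pin2, Pd(dppf)Cl2 (5 mol%), KOAc, 1,4-dioxane, 90 °C; then 30% H2O2, THF/aq NaHCO3, 0 °C → rt; Na2S2O3, dilute HCl wash
Reagents that add atoms: hydrogen peroxide, OO (the phenol oxygen); bis(pinacolato)diboron, CC1(C)OB(OC1(C)C)B1OC(C)(C)C(C)(C)O1 (boron of 13 only, lost again)
Why: Miyaura borylation followed by oxidative ipso-hydroxylation (1,2-aryl shift from boron to oxygen) puts OH exactly where Br stood; acetate and bicarbonate are too weak to open the lactone or epimerise C3, which is in any case the thermodynamically preferred trans isomer.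

**Compound list**
1 | methyl eugenol (4-allyl-1,2-dimethoxybenzene) | COc1ccc(CC=C)cc1OC | starting material
2 | trichloroacetyl chloride | ClC(=O)C(Cl)(Cl)Cl | starting material
3 | dichloroketene (not isolated) | ClC(Cl)=C=O | intermediate
4 | rac-2,2-dichloro-3-(3,4-dimethoxybenzyl)cyclobutan-1-one | COc1ccc(CC2CC(=O)C2(Cl)Cl)cc1OC | intermediate
5 | 2-chloro-3-(3,4-dimethoxybenzyl)cyclobutan-1-one, racemic cis/trans mixture (not isolated) | COc1ccc(CC2CC(=O)C2Cl)cc1OC | intermediate
6 | 3-(3,4-dimethoxybenzyl)cyclobutan-1-one (achiral) | COc1ccc(CC2CC(=O)C2)cc1OC | intermediate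
7 | 3-(3,4-dimethoxybenzyl)-1-hydroperoxycyclobutan-1-ol, Criegee adduct (not isolated) | COc1ccc(CC2CC(O)(OO)C2)cc1OC | intermediate
8 | (R)-4-(3,4-dimethoxybenzyl)dihydrofuran-2(3H)-one | COc1ccc(C[C@H]2COC(=O)C2)cc1OC | intermediate
9 | 3-bromo-4,5-dimethoxybenzyl alcohol | OCc1cc(Br)c(OC)c(OC)c1 | starting material
10 | 3-bromo-4,5-dimethoxybenzyl bromide | BrCc1cc(Br)c(OC)c(OC)c1 | intermediate
11 | lithium (R)-4-(3,4-dimethoxybenzyl)-4,5-dihydrofuran-2-olate, enolate of 8 (not isolated) | COc1ccc(C[C@H]2COC([O-])=C2)cc1OC.[Li+] | intermediate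
12 | (3R,4R)-3-(3-bromo-4,5-dimethoxybenzyl)-4-(3,4-dimethoxybenzyl)dihydrofuran-2(3H)-one | COc1ccc(C[C@H]2COC(=O)[C@@H]2Cc2cc(Br)c(OC)c(OC)c2)cc1OC | intermediate
13 | (3R,4R)-4-(3,4-dimethoxybenzyl)-3-[3,4-dimethoxy-5-(4,4,5,5-tetramethyl-1,3,2-dioxaborolan-2-yl)benzyl]dihydrofuran-2(3H)-one (not isolated) | COc1ccc(C[C@H]2COC(=O)[C@@H]2Cc2cc(B3OC(C)(C)C(C)(C)O3)c(OC)c(OC)c2)cc1OC | intermediate
14 | (3R,4R)-4-(3,4-dimethoxybenzyl)-3-(3-hydroxy-4,5-dimethoxybenzyl)dihydrofuran-2(3H)-one | COc1ccc(C[C@H]2COC(=O)[C@@H]2Cc2cc(O)c(OC)c(OC)c2)cc1OC | target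

**Totals**
Total step count: 6. Longest linear sequence: 5 (steps 1, 2, 3, 5, 6).

**Three steps most likely to fail**

Step 3 (the proposed new Baeyer–Villiger desymmetrisation). The stereocentre is remote from the carbonyl and the benzyl group is flexible, so the ee may fall short, and water may slow the catalyst at −40 °C. The ee is checked on 8 by chiral HPLC. The fallback uses known chemistry and sets out from 6. Enantioselective deprotonation with a chiral lithium amide (lithium bis(1-phenylethyl)amide, the antipode that gives the R product, TMSCl in-situ quench, THF, −100 °C) gives (R)-{[3-(3,4-dimethoxybenzyl)cyclobut-1-en-1-yl]oxy}trimethylsilane F1. Ozonolysis of the enol ether double bond (O3, CH2Cl2/MeOH, −78 °C) with NaBH4 work-up gives (R)-4-(3,4-dimethoxyphenyl)-3-(hydroxymethyl)butanoic acid F2, which closes on acidification and comes back to the route at 8.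

Step 6 (borylation/oxidation on the full skeleton). The electron-rich, ortho-methoxy aryl bromide may borylate slowly or protodebrominate, and the des-bromo lactone would be hard to separate. The fallback sets out from 12 and replaces the C–B detour by a direct palladium-catalysed C–O coupling with a hydroxide surrogate: (E)-benzaldoxime, tBuBrettPhos palladacycle precatalyst, Cs2CO3, DMF, 80 °C. This gives O-(5-{[(3R,4R)-4-(3,4-dimethoxybenzyl)-2-oxooxolan-3-yl]methyl}-2,3-dimethoxyphenyl) (E)-benzaldoxime F3, which fragments under the same base to the phenoxide and, after acidic work-up, comes back at 14.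

Step 1 (dichloroketene cycloaddition). Dichloroketene polymerises readily and unactivated terminal alkenes react only moderately, so the yield may be low. The fallback sets out from 1 and uses a keteniminium [2+2] instead. N,N-Dimethylacetamide, Tf2O and 2,4,6-collidine in 1,2-dichloroethane at reflux generate N,N-dimethylketeniminium triflate F4, which adds to the alkene to give N-[3-(3,4-dimethoxybenzyl)cyclobutylidene]-N-methylmethanaminium triflate F5. Aqueous NaHCO3 hydrolysis comes back to the route at 6, bypassing 4 and 5.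

**Further compounds**
F1 | step 3 | (R)-{[3-(3,4-dimethoxybenzyl)cyclobut-1-en-1-yl]oxy}trimethylsilane | COc1ccc(C[C@@H]2CC(O[Si](C)(C)C)=C2)cc1OC
F2 | step 3 | (R)-4-(3,4-dimethoxyphenyl)-3-(hydroxymethyl)butanoic acid | COc1ccc(C[C@H](CC(=O)O)CO)cc1OC
F3 | step 6 | O-(5-{[(3R,4R)-4-(3,4-dimethoxybenzyl)-2-oxooxolan-3-yl]methyl}-2,3-dimethoxyphenyl) (E)-benzaldoxime | COc1ccc(C[C@H]2COC(=O)[C@@H]2Cc2cc(O/N=C/c3ccccc3)c(OC)c(OC)c2)cc1OC
F4 | step 1 | N,N-dimethylketeniminium triflate | C[N+](C)=C=C.[O-]S(=O)(=O)C(F)(F)F
F5 | step 1 | N-[3-(3,4-dimethoxybenzyl)cyclobutylidene]-N-methylmethanaminium triflate | C[N+](C)=C1CC(Cc2ccc(OC)c(OC)c2)C1.[O-]S(=O)(=O)C(F)(F)F
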